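**Plan**
- Retrosynthesis: remove the two benzyl ethers, then cut the furan O1'–C2' bond (primed atoms = benzofuran) to a 2‑hydroxystilbene, then cut the C2'=C3' alkene (Wittig) into a flavan‑8‑carbaldehyde and a 2‑hydroxybenzylphosphonium salt.
- Enabling feature: C2' is benzylic to flavan ring A, whose oxygens at C7 and C8a stabilize positive charge there, so oxidation of the hydroxystilbene can forge O1'–C2'.
- Forward, flavan half: (2S)‑alpinetin already holds the chroman ring; the C4 carbonyl is removed, the C7 phenol benzylated and C8 formylated by way of the C8 bromide.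
- Forward, phenol half: 2,4‑dihydroxy‑3‑methylbenzaldehyde is benzylated and methylated, and the missing ortho oxygen is installed by hydroxyl‑directed C–H silylation and oxidation.
- Union and end: Wittig olefination joins the halves, anodic dehydrogenative C–O closure builds the furan (the only ring made), and hydrogenolysis frees both phenols.
- Stereochemistry: the single centre C2 (S) comes from alpinetin and no later step touches it.

Key step: step 12

Assumption: commercial alpinetin is taken as the (2S)‑enantiomer of high enantiomeric purity; stilbene 18 is expected as an E/Z mixture, is drawn as E and is used without separation.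

Step 1
Reactants: 1 alpinetin [(2S)-7-hydroxy-5-methoxyflavanone]
Product: 2 (2S,4S)-5-methoxy-2-phenylchroman-4,7-diol
Conditions: NaBH4, THF/MeOH, 0 °C to rt
Reagents that add atoms: none
Why: Borohydride reduction of the aryl ketone needs neither strong base nor heat, so the pyranone does not open by retro-oxa-Michael reaction and C2 stays S; the new C4 carbinol centre (expected 2,4-cis from axial hydride delivery) is erased in step 2.

Step 2
Reactants: 2 (2S,4S)-5-methoxy-2-phenylchroman-4,7-diol
Product: 3 (2S)-5-methoxy-2-phenylchroman-7-ol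
Conditions: Et3SiH, TFA, CH2Cl2, 0 °C (2 added slowly to excess silane)
Reagents that add atoms: none
Why: Ionic hydrogenation (Kursanov–Parnes type): the C4 carbinol ionizes to a cation stabilized by the C5 and C7 oxygens and O1 and is reduced by the silane, while the C2–O1 bond, benzylic only to an unactivated phenyl, should not ionize, so C2 is retained.

Step 3
Reactants: 3 (2S)-5-methoxy-2-phenylchroman-7-ol; 4 benzyl bromide
Product: 5 (2S)-7-(benzyloxy)-5-methoxy-2-phenylchroman
Conditions: BnBr, K2CO3, DMF, rt
Reagents that add atoms: benzyl bromide (4), BrCc1ccccc1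
Why: Williamson etherification of the only phenol; with the carbonyl gone the flavan is insensitive to carbonate base.

Step 4
Reactants: 5 (2S)-7-(benzyloxy)-5-methoxy-2-phenylchroman
Product: 6 (2S)-7-(benzyloxy)-8-bromo-5-methoxy-2-phenylchroman
Conditions: NBS (1.0 equiv), CH2Cl2, −20 °C to 0 °C, dark
Reagents that add atoms: N-bromosuccinimide, O=C1CCC(=O)N1Br
Why: Electrophilic aromatic bromination; in 5,7-dialkoxyflavans C8, next to the tied-back ring oxygen, is the position normally attacked in preference to C6 between two free alkoxy groups, and ionic conditions in the dark leave the benzylic C–H bonds alone.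

Step 5
Reactants: 6 (2S)-7-(benzyloxy)-8-bromo-5-methoxy-2-phenylchroman
Product: 8 (2S)-7-(benzyloxy)-5-methoxy-2-phenylchroman-8-carbaldehyde, via 8-lithioflavan 7 (not isolated)
Conditions: n-BuLi, THF, −78 °C; then DMF, −78 °C to 0 °C; aqueous work-up
Reagents that add atoms: N,N-dimethylformamide, CN(C)C=O
Why: Bromine–lithium exchange at −78 °C outruns deprotonation at C2–H or OCH2Ph, and the aryllithium is formylated by DMF (Bouveault-type formylation).

Step 6
Reactants: 9 2,4-dihydroxy-3-methylbenzaldehyde; 4 benzyl bromide
Product: 10 4-(benzyloxy)-2-hydroxy-3-methylbenzaldehyde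
Conditions: BnBr (1.05 equiv), K2CO3 (1.0 equiv), acetone, rt
Reagents that add atoms: benzyl bromide (4), BrCc1ccccc1
Why: Williamson etherification selective for the C4 hydroxyl, because the C2 hydroxyl is hydrogen-bonded to the aldehyde and flanked on both sides.

Step 7
Reactants: 10 4-(benzyloxy)-2-hydroxy-3-methylbenzaldehyde
Product: 11 4-(benzyloxy)-2-methoxy-3-methylbenzaldehyde
Conditions: MeI, K2CO3, DMF, 40 °C
Reagents that add atoms: iodomethane, CI
Why: Williamson methylation of the remaining chelated phenol under slightly more forcing conditions.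

Step 8
Reactants: 11 4-(benzyloxy)-2-methoxy-3-methylbenzaldehyde
Product: 12 [4-(benzyloxy)-2-methoxy-3-methylphenyl]methanol
Conditions: NaBH4, MeOH, 0 °C
Reagents that add atoms: none
Why: Borohydride reduction of the aldehyde gives the benzylic alcohol that directs the C–H functionalization of step 9.

Step 9
Reactants: 12 [4-(benzyloxy)-2-methoxy-3-methylphenyl]methanol
Product: 15 5-(benzyloxy)-2-(hydroxymethyl)-3-methoxy-4-methylphenol, via hydrosilyl ether 13 (not isolated), via benzoxasilole 14 (not isolated)
Conditions: Et2SiH2, [Ir(cod)OMe]2 (cat.), THF, rt; then [Ir(cod)OMe]2 (cat.), 1,10-phenanthroline, norbornene, THF, 80 °C; then H2O2, KHCO3, THF/MeOH, rt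
Reagents that add atoms: hydrogen peroxide, OO
Why: Hydroxyl-directed arene ortho-silylation followed by Tamao–Fleming oxidation: dehydrogenative silylation gives the hydrosilyl ether, iridium-catalysed C–H silylation closes the oxasilole at the only free ortho position, and peroxide turns the aryl–Si bond into the phenol, so the oxygen is placed without regiochemical ambiguity (silicon from Et2SiH2 is carried only in 13 and 14).

Step 10
Reactants: 15 5-(benzyloxy)-2-(hydroxymethyl)-3-methoxy-4-methylphenol
Product: 16 [4-(benzyloxy)-6-hydroxy-2-methoxy-3-methylbenzyl]triphenylphosphonium bromide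
Conditions: PPh3·HBr, MeCN, reflux
Reagents that add atoms: triphenylphosphine hydrobromide, [Br-].c1ccc(cc1)[PH+](c1ccccc1)c1ccccc1
Why: Acid-promoted ionization of the electron-rich salicyl alcohol to an o-quinone methide and its capture by PPh3 is the standard preparation of 2-hydroxybenzylphosphonium salts, and aryl benzyl and methyl ethers tolerate the reagent.

Step 11
Reactants: 16 [4-(benzyloxy)-6-hydroxy-2-methoxy-3-methylbenzyl]triphenylphosphonium bromide; 8 (2S)-7-(benzyloxy)-5-methoxy-2-phenylchroman-8-carbaldehyde
Product: 18 5-(benzyloxy)-2-{(E)-2-[(2S)-7-(benzyloxy)-5-methoxy-2-phenylchroman-8-yl]ethenyl}-3-methoxy-4-methylphenol, via phenolate ylide 17 (not isolated)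
Conditions: LiN(SiMe3)2 (2.2 equiv), THF, −78 °C to rt; aqueous work-up
Reagents that add atoms: none
Why: Wittig olefination: two equivalents of base give the phenolate ylide, which adds to the aldehyde and expels Ph3PO; the alkene geometry does not matter because both isomers feed the same oxidized intermediate in step 12.

Step 12
Reactants: 18 5-(benzyloxy)-2-{(E)-2-[(2S)-7-(benzyloxy)-5-methoxy-2-phenylchroman-8-yl]ethenyl}-3-methoxy-4-methylphenol
Product: 19 (2S)-7-(benzyloxy)-8-[6-(benzyloxy)-4-methoxy-5-methyl-1-benzofuran-2-yl]-5-methoxy-2-phenylchroman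
Conditions: undivided cell, graphite anode, Pt cathode, potential held at the first anodic wave (2.0–2.2 F/mol), n-Bu4NPF6, 2,6-lutidine, MeCN/HFIP 4:1, rt, dilute
Reagents that add atoms: none
Why: Proposed new method: the anode should take two electrons and one proton from the phenol–stilbene to give a phenoxonium (o-quinone-methide-type) cation whose charge is delocalized to C2', the carbon benzylic to flavan ring A and stabilized by its oxygens at C7 and C8a; the phenolic oxygen bonds to C2', loss of the C2' proton aromatizes the furan, and the protons are reduced to H2 at the cathode. The closest known reaction type is the oxidative cyclization of 2-hydroxystilbenes to 2-arylbenzofurans with I2 or PhI(OAc)2, together with anodic dehydrogenative cyclizations of phenols onto alkenes. The furan ring closes by a formally 5-endo O–C bond formation that is easy here because the electrophile is a delocalized oxapentadienyl cation, not a neutral alkene, and bond rotation in the oxidized state lets either alkene isomer close. No stereocentre is created and C2 of the flavan is not involved. The selectivity needed is oxidation of the one free phenol–stilbene in preference to the benzyl ethers, the flavan and the benzofuran product, which is secured by protection of the other two hydroxyls, by base-assisted (2,6-lutidine) phenol oxidation at the lowest wave with the potential held there and the charge limited to about 2 F/mol, and by a methanol-free HFIP/MeCN medium that cannot capture the cation.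

Step 13
Reactants: 19 (2S)-7-(benzyloxy)-8-[6-(benzyloxy)-4-methoxy-5-methyl-1-benzofuran-2-yl]-5-methoxy-2-phenylchroman
Product: 20 2-[(2S)-7-hydroxy-5-methoxy-2-phenylchroman-8-yl]-4-methoxy-5-methyl-1-benzofuran-6-ol (CNP0000229.1)
Conditions: H2 (1 atm), Pd/C (palladium on carbon), EtOAc/MeOH, rt, stopped at full debenzylation
Reagents that add atoms: none
Why: Catalytic hydrogenolysis of the two aryl benzyl ethers under neutral conditions should spare the aryl methyl ethers, the benzofuran and the cyclic benzylic C2–O1 ether, leaving C2 as S.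

**Compound list**
1 | alpinetin, (2S)-7-hydroxy-5-methoxyflavanone | O=C1C[C@@H](c2ccccc2)Oc2cc(O)cc(OC)c12 | starting material
2 | (2S,4S)-5-methoxy-2-phenylchroman-4,7-diol (2,4-cis flavan-4-ol) | O[C@H]1C[C@@H](c2ccccc2)Oc2cc(O)cc(OC)c12 | intermediate
3 | (2S)-5-methoxy-2-phenylchroman-7-ol | COc1cc(O)cc2c1CC[C@@H](c1ccccc1)O2 | intermediate
4 | benzyl bromide | BrCc1ccccc1 | starting material
5 | (2S)-7-(benzyloxy)-5-methoxy-2-phenylchroman | COc1cc(OCc2ccccc2)cc2c1CC[C@@H](c1ccccc1)O2 | intermediate
6 | (2S)-7-(benzyloxy)-8-bromo-5-methoxy-2-phenylchroman | COc1cc(OCc2ccccc2)c(Br)c2c1CC[C@@H](c1ccccc1)O2 | intermediate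
7 | [(2S)-7-(benzyloxy)-5-methoxy-2-phenylchroman-8-yl]lithium (formed in the flask) | COc1cc(OCc2ccccc2)c([Li])c2c1CC[C@@H](c1ccccc1)O2 | intermediate
8 | (2S)-7-(benzyloxy)-5-methoxy-2-phenylchroman-8-carbaldehyde | COc1cc(OCc2ccccc2)c(C=O)c2c1CC[C@@H](c1ccccc1)O2 | intermediate
9 | 2,4-dihydroxy-3-methylbenzaldehyde | Cc1c(O)ccc(C=O)c1O | starting material
10 | 4-(benzyloxy)-2-hydroxy-3-methylbenzaldehyde | Cc1c(OCc2ccccc2)ccc(C=O)c1O | intermediate
11 | 4-(benzyloxy)-2-methoxy-3-methylbenzaldehyde | COc1c(C)c(OCc2ccccc2)ccc1C=O | intermediate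
12 | [4-(benzyloxy)-2-methoxy-3-methylphenyl]methanol | COc1c(C)c(OCc2ccccc2)ccc1CO | intermediate
13 | {[4-(benzyloxy)-2-methoxy-3-methylphenyl]methoxy}diethylsilane (formed in the flask) | COc1c(C)c(OCc2ccccc2)ccc1CO[SiH](CC)CC | intermediate
14 | 6-(benzyloxy)-1,1-diethyl-4-methoxy-5-methyl-1,3-dihydro-2,1-benzoxasilole (formed in the flask) | COc1c(C)c(OCc2ccccc2)cc2c1CO[Si]2(CC)CC | intermediate
15 | 5-(benzyloxy)-2-(hydroxymethyl)-3-methoxy-4-methylphenol | COc1c(C)c(OCc2ccccc2)cc(O)c1CO | intermediate
16 | [4-(benzyloxy)-6-hydroxy-2-methoxy-3-methylbenzyl]triphenylphosphonium bromide | COc1c(C)c(OCc2ccccc2)cc(O)c1C[P+](c1ccccc1)(c1ccccc1)c1ccccc1.[Br-] | intermediate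
17 | lithium 5-(benzyloxy)-3-methoxy-4-methyl-2-[(triphenyl-λ5-phosphanylidene)methyl]phenolate (formed in the flask) | COc1c(C)c(OCc2ccccc2)cc([O-])c1C=P(c1ccccc1)(c1ccccc1)c1ccccc1.[Li+] | intermediate
18 | 5-(benzyloxy)-2-{(E)-2-[(2S)-7-(benzyloxy)-5-methoxy-2-phenylchroman-8-yl]ethenyl}-3-methoxy-4-methylphenol (E shown; Z isomer equally usable) | COc1c(C)c(OCc2ccccc2)cc(O)c1/C=C/c1c(OCc2ccccc2)cc(OC)c2CC[C@@H](c3ccccc3)Oc12 | intermediate
19 | (2S)-7-(benzyloxy)-8-[6-(benzyloxy)-4-methoxy-5-methyl-1-benzofuran-2-yl]-5-methoxy-2-phenylchroman | COc1cc(OCc2ccccc2)c(-c2cc3c(OC)c(C)c(OCc4ccccc4)cc3o2)c2c1CC[C@@H](c1ccccc1)O2 | intermediate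
20 | 2-[(2S)-7-hydroxy-5-methoxy-2-phenylchroman-8-yl]-4-methoxy-5-methyl-1-benzofuran-6-ol (CNP0000229.1) | COc1cc(O)c(-c2cc3c(OC)c(C)c(O)cc3o2)c2c1CC[C@@H](c1ccccc1)O2 | target

Total step count: 13.
Longest linear sequence: 8 steps (steps 1–5, then 11–13; the branch of steps 6–10, then 11–13, is equally long).

**Steps most likely to fail**

Step 12 (the proposed new method). The electrolysis may go astray in several ways:
- over-oxidation of the electron-rich benzofuran once it forms;
- dimerization of the phenoxyl radical before the second electron is removed;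
- capture of the cation by the medium, or fouling of the anode.

The fallback uses known chemistry and sets out from aldehyde 8 and phosphonium salt 16. Pinnick oxidation of 8 (NaClO2, NaH2PO4, 2-methyl-2-butene, t-BuOH/H2O) would give (2S)-7-(benzyloxy)-5-methoxy-2-phenylchroman-8-carboxylic acid F1. Oxalyl chloride with catalytic DMF in CH2Cl2 would convert it into (2S)-7-(benzyloxy)-5-methoxy-2-phenylchroman-8-carbonyl chloride F2. With 16 and Et3N in toluene, F2 would acylate the phenol to give [4-(benzyloxy)-6-{[(2S)-7-(benzyloxy)-5-methoxy-2-phenylchroman-8-carbonyl]oxy}-2-methoxy-3-methylbenzyl]triphenylphosphonium bromide F3. Further Et3N at reflux would close F3 by intramolecular Wittig olefination of the ester carbonyl. This returns to the route at 19.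

Step 9. The directed C–H silylation may stall or go astray with a primary benzylic silyl ether (second silylation to the dialkoxysilane, slow cyclization next to the electron-rich ring). The peroxide step may also degrade the electron-rich salicyl alcohol. The fallback sets out from aldehyde 11. Directed ortho-lithiation of the aldehyde, masked in situ with LiN(Me)CH2CH2NMe2 (n-BuLi, THF, −20 °C), followed by trapping with B(OMe)3 and oxidation with H2O2 in the same flask, would give 4-(benzyloxy)-6-hydroxy-2-methoxy-3-methylbenzaldehyde F4. NaBH4 reduction of F4 in MeOH returns to the route at 15.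

Step 11. Addition of the phenolate ylide to a di-ortho-substituted, electron-rich aldehyde may be slow. On warming, the phenolate may lose PPh3 (o-quinone methide formation) faster than it olefinates. The fallback sets out from phosphonium salt 16 and bromide 6 and replaces carbonyl olefination by a palladium-catalysed coupling. Wittig methylenation of 16 with aqueous formaldehyde and K2CO3 would give 5-(benzyloxy)-2-ethenyl-3-methoxy-4-methylphenol F5. Mizoroki–Heck coupling of F5 with 6 (Pd(OAc)2, [HP(t-Bu)3]BF4, Cy2NMe, dioxane, 100 °C) returns to the route at 18 as the E isomer and makes step 5 unnecessary.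

Further compounds
F1 | step 12 | (2S)-7-(benzyloxy)-5-methoxy-2-phenylchroman-8-carboxylic acid | COc1cc(OCc2ccccc2)c(C(=O)O)c2c1CC[C@@H](c1ccccc1)O2
F2 | step 12 | (2S)-7-(benzyloxy)-5-methoxy-2-phenylchroman-8-carbonyl chloride | COc1cc(OCc2ccccc2)c(C(=O)Cl)c2c1CC[C@@H](c1ccccc1)O2
F3 | step 12 | [4-(benzyloxy)-6-{[(2S)-7-(benzyloxy)-5-methoxy-2-phenylchroman-8-carbonyl]oxy}-2-methoxy-3-methylbenzyl]triphenylphosphonium bromide | COc1cc(OCc2ccccc2)c(C(=O)Oc2cc(OCc3ccccc3)c(C)c(OC)c2C[P+](c2ccccc2)(c2ccccc2)c2ccccc2)c2c1CC[C@@H](c1ccccc1)O2.[Br-]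
F4 | step 9 | 4-(benzyloxy)-6-hydroxy-2-methoxy-3-methylbenzaldehyde | COc1c(C)c(OCc2ccccc2)cc(O)c1C=O
F5 | step 11 | 5-(benzyloxy)-2-ethenyl-3-methoxy-4-methylphenol | COc1c(C)c(OCc2ccccc2)cc(O)c1C=C
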